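**Remark (assumption on numbering):** chain locants C1–C7 run from the benzylic carbon on the 4-hydroxy-3,5-dimethoxyphenyl (syringyl) ring (C1) to the benzylic carbon on the 4-hydroxy-3-methoxyphenyl (guaiacyl) ring (C7) and are kept for all intermediates; in this numbering the target 11 is (3R,5S), the syn-diol.

## Analysis of the target

- The target 11 is an open-chain 1,7-diarylheptane with a syringyl ring on C1 and a guaiacyl ring on C7; both arenes can be bought and no ring has to be built.
- The only stereocentres are the carbinol carbons C3 (R) and C5 (S), separated by the C4 methylene: a syn-1,3-diol.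
- The molecule is pseudo-meso. With two identical aryl groups it would be achiral; the single element of dissymmetry is the second methoxy group of the syringyl ring, six bonds from C3.
- Relative configuration is therefore the easy part. Absolute configuration is the same problem as telling the two chain ends apart. A reagent that delivers the same absolute sense to both carbinols gives the anti diastereomer, and any syn-selective route through an intermediate with indistinguishable ends gives the racemate.
- The two free phenols are electron-rich (oxidation, quinone-methide formation, quenching of organometallics) and are best carried as benzyl ethers. In unsaturated intermediates the C3–O and C5–O bonds become allylic and can ionise or be hydrogenolysed.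
- The feature exploited: C2–C3–C4–C5–C6 with the two cis oxygens on C3 and C5 is the skeleton of cis-cyclopent-4-ene-1,3-diol (1), with C2 and C6 as its olefinic carbons. A meso ring therefore already holds the syn relationship, and the whole stereochemical task becomes one choice between two enantiotopic olefinic carbons.

## Retrosynthetic reasoning

**11 ⇐ 9.** The C1=C2 and C6=C7 double bonds, two O-benzyl groups and a benzylidene acetal on O3/O5 are all retro-added. All are removed by hydrogen on palladium in one operation, so protecting groups and alkene geometry cost no extra step. The forward reaction must saturate the styryl bonds without cleaving the allylic C–O bonds first.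

**9 ⇐ 5 + 8.** The C1=C2 bond is cut by cross-metathesis between the terminal vinyl group of dioxane 5 and the syringyl styrene 8. This joins the second aryl unit to an already enantio-defined core; the only requirement is that the existing styryl bond of 5 stays out of the metathesis.

**5 ⇐ 2 + 4 (key disconnection).** The C6=C7 bond of 5 is cut and C2 is reconnected to C6, which closes the five-membered ring of the meso bicyclic acetal 2 and releases the guaiacyl styrene 4.

- Forward, this is a catalytic asymmetric ring-opening/cross-metathesis.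
- A chiral catalyst decides which olefinic carbon of 2 receives the guaiacyl-CH= unit. This one decision fixes the absolute configuration of C3 and C5 together and makes the two ends chemically different (styryl against vinyl).
- The precursor 2 is achiral and one step from a catalogue diol.
- The order of the two styrenes is itself a control element: the same catalyst antipode with 8 first and 4 second would lead to the enantiomer of 11.

**2 ⇐ 1.** The acetal bridge over O3 and O5 is removed. It has three jobs: it turns a low-strain cyclopentene into a bicyclo[3.2.1]octene that opens irreversibly, it blocks one face of the olefin, and it is the diol protecting group that leaves by hydrogenolysis at the end.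

**4 ⇐ 3 and 8 ⇐ 7 ⇐ 6.** Each styrene comes from the corresponding benzaldehyde by Wittig methylenation; 7 is the benzyl ether of 6.

## Alternatives that were turned down

**Alternative 1:** the textbook route.
- Disconnection: the C3–C4 bond by an aldol reaction, followed by 1,3-syn reduction.
- Forward key step: a diisopinocampheylboron enolate of a 4-arylbutan-2-one adds to a 3-arylpropanal to give (5R)-1-[4-(benzyloxy)-3-methoxyphenyl]-7-[4-(benzyloxy)-3,5-dimethoxyphenyl]-5-hydroxyheptan-3-one A1 (locants of this name count from the guaiacyl end), followed by chelation-controlled borohydride reduction.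
- Why turned down: C3 and C5 are set in two separate events under two different control elements, although they are mirror images of each other apart from the remote methoxy group. Reagent control in methyl-ketone boron aldols with unbranched aldehydes is moderate. A1 is a β-hydroxy ketone that dehydrates easily to the conjugated enone and can retro-aldolise. Two differently elaborated C6–C4 and C6–C3 chains have to be prepared first, which makes the sequence longer than the one chosen.

**Alternative 2:** the biomimetic route.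
- Disconnection: C1=C2 and C6=C7 by a curcuminoid-type double condensation, then reduction.
- Forward key step: mixed condensation of a boron-complexed pentane-2,4-dione with the two aryl aldehydes gives (1E,6E)-1-(4-hydroxy-3,5-dimethoxyphenyl)-7-(4-hydroxy-3-methoxyphenyl)hepta-1,6-diene-3,5-dione A2; hydrogenation gives 1-(4-hydroxy-3,5-dimethoxyphenyl)-7-(4-hydroxy-3-methoxyphenyl)heptane-3,5-dione A3, which is then reduced.
- Why turned down: the two carbonyl groups of A3 differ only through the remote methoxy group, so no reducing agent can choose between them. A catalyst that reduces both with the same facial sense gives the anti diol. A catalyst-controlled first reduction followed by a syn-directed second one gives the two regioisomeric hydroxy ketones in equal amounts, and these lead to opposite enantiomers of the syn diol, a racemate by construction. The mixed condensation also gives a statistical mixture of three curcuminoids.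

**Alternative 3:** hemiacetal/oxa-Michael relay.
- Disconnection: the C5–O bond, with C7 carried as an aryl ketone.
- Forward key step: asymmetric allylation of a 3-arylpropanal and cross-metathesis with an aryl vinyl ketone give (2E,5R)-1-[4-(benzyloxy)-3-methoxyphenyl]-7-[4-(benzyloxy)-3,5-dimethoxyphenyl]-5-hydroxyhept-2-en-1-one A4 (locants of this name count from the guaiacyl end). An aromatic aldehyde and catalytic alkoxide convert A4 under equilibrating conditions into 1-[4-(benzyloxy)-3-methoxyphenyl]-2-[(2R,4R,6R)-6-{2-[4-(benzyloxy)-3,5-dimethoxyphenyl]ethyl}-2-phenyl-1,3-dioxan-4-yl]ethan-1-one A5; global hydrogenolysis follows.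
- Why turned down: stereochemistry is passed on one centre at a time (absolute from the allylation reagent, relative by equilibration). C7 is carried at the ketone oxidation level and must be erased by benzylic hydrogenolysis. The aryl vinyl ketone polymerises easily. The linear sequence from the aldehyde precursor is about twice as long as the chosen one.

Key step: step 3

## Route

Step 1
Reactants: 1 cis-cyclopent-4-ene-1,3-diol (meso, (1R,3S))
Product: 2 (1R,3s,5S)-3-phenyl-2,4-dioxabicyclo[3.2.1]oct-6-ene (meso benzylidene acetal, phenyl exo, i.e. anti to the olefinic bridge)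
Conditions: PhCH(OMe)2 (1.1 equiv), PPTS (5 mol %), toluene, 45 °C, reduced pressure (MeOH removed)
Reagents that add atoms: benzaldehyde dimethyl acetal, COC(OC)c1ccccc1
Why: Acid-catalysed transacetalisation; the cis-1,3-diol on the cyclopentene envelope presents both oxygens pseudo-diaxially so that a six-membered 1,3-dioxane closes, removal of methanol drives the equilibrium, and the phenyl group takes the unhindered exo position under thermodynamic control, which keeps the product meso.

Step 2
Reactants: 3 4-(benzyloxy)-3-methoxybenzaldehyde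
Product: 4 1-(benzyloxy)-4-ethenyl-2-methoxybenzene
Conditions: Ph3PCH3Br, KOtBu, THF, 0 °C to rt
Reagents that add atoms: methyltriphenylphosphonium bromide, C[P+](c1ccccc1)(c1ccccc1)c1ccccc1.[Br-]
Why: Wittig methylenation of a non-enolisable aryl aldehyde; the benzyl ether is inert to the ylide.

Step 3
Reactants: 2 (1R,3s,5S)-3-phenyl-2,4-dioxabicyclo[3.2.1]oct-6-ene; 4 1-(benzyloxy)-4-ethenyl-2-methoxybenzene
Product: 5 (2S,4R,6S)-4-{(E)-2-[4-(benzyloxy)-3-methoxyphenyl]ethenyl}-6-ethenyl-2-phenyl-1,3-dioxane (4,6-cis, phenyl trans to both alkenyl groups)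
Conditions: 4 (4 equiv), enantiopure Ru isopropoxybenzylidene complex with a bidentate N-heterocyclic carbene–biaryloxide ligand (5 mol %), THF, 22 °C
Reagents that add atoms: none
Why: Catalytic asymmetric ring-opening/cross-metathesis, a reaction type established for meso norbornenes and 8-oxa- and 8-azabicyclo[3.2.1]oct-6-enes with styrenes; 2 is a carbocyclic member of the same bicyclo[3.2.1]oct-6-ene class. The Ru benzylidene formed from 4 adds to the strained ring olefin (C2=C6) from the open face syn to the C4 methylene bridge, the metallacyclobutane cycloreverts with opening of the five-membered ring, and a second molecule of 4 turns over the resulting alkylidene, leaving the terminal vinyl group on C2 and regenerating the benzylidene. No ring is closed: the cyclopentene is opened and the 1,3-dioxane of 2 is carried into 5 unchanged. No stereocentre is created from nothing; the syn relation of C3 and C5 is inherited from 1, and their absolute configuration is fixed here by which of the two enantiotopic olefinic carbons receives the ArCH= unit, decided by the chiral ligand sphere in the metallacyclobutane-forming step. The selectivities needed are this enantiotopic-carbon selection and mono-opening without oligomerisation; the rigid bicycle (one accessible face, bridge next to the reacting bond), the excess of 4 and the release of ring strain, which makes the opening irreversible and the ratio kinetic, should secure them. The E/Z ratio of the new C6=C7 bond does not matter because this bond is hydrogenated in step 7. The ligand antipode is the one that places the guaiacyl unit on C6; the sense of induction cannot be predicted with confidence for this bicycle and is to be assigned in a pilot run by correlation with 11. The acetal carbon is untouched, so the phenyl group ends up trans to both alkenyl groups.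

Step 4
Reactants: 6 4-hydroxy-3,5-dimethoxybenzaldehyde (syringaldehyde)
Product: 7 4-(benzyloxy)-3,5-dimethoxybenzaldehyde
Conditions: BnBr, K2CO3, DMF, 60 °C
Reagents that add atoms: benzyl bromide, BrCc1ccccc1
Why: Williamson etherification; the phenoxide flanked by two methoxy groups is hindered but reacts cleanly with a benzylic bromide in a dipolar aprotic solvent.

Step 5
Reactants: 7 4-(benzyloxy)-3,5-dimethoxybenzaldehyde
Product: 8 2-(benzyloxy)-5-ethenyl-1,3-dimethoxybenzene
Conditions: Ph3PCH3Br, KOtBu, THF, 0 °C to rt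
Reagents that add atoms: methyltriphenylphosphonium bromide, C[P+](c1ccccc1)(c1ccccc1)c1ccccc1.[Br-]
Why: Wittig methylenation as in step 2.

Step 6
Reactants: 5 (2S,4R,6S)-4-{(E)-2-[4-(benzyloxy)-3-methoxyphenyl]ethenyl}-6-ethenyl-2-phenyl-1,3-dioxane; 8 2-(benzyloxy)-5-ethenyl-1,3-dimethoxybenzene
Product: 9 (2R,4S,6R)-4-{(E)-2-[4-(benzyloxy)-3,5-dimethoxyphenyl]ethenyl}-6-{(E)-2-[4-(benzyloxy)-3-methoxyphenyl]ethenyl}-2-phenyl-1,3-dioxane
Conditions: 8 (3 equiv), Ru(=CH-2-iPrOC6H4)(SIMes)Cl2 (5 mol %), CH2Cl2, 40 °C, argon sparge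
Reagents that add atoms: none
Why: Olefin cross-metathesis between a reactive styrene and the monosubstituted vinyl group of 5 forms C1=C2 with loss of ethene; the internal styryl bond of 5 is 1,2-disubstituted and flanked by a branched carbon, so it should react much more slowly, and the geometry of the new bond is irrelevant because it is hydrogenated next.

Step 7
Reactants: 9 (2R,4S,6R)-4-{(E)-2-[4-(benzyloxy)-3,5-dimethoxyphenyl]ethenyl}-6-{(E)-2-[4-(benzyloxy)-3-methoxyphenyl]ethenyl}-2-phenyl-1,3-dioxane
Product: 11 (3R,5S)-1-(4-hydroxy-3,5-dimethoxyphenyl)-7-(4-hydroxy-3-methoxyphenyl)heptane-3,5-diol, via 4-{2-[(2R,4R,6S)-6-[2-(4-hydroxy-3-methoxyphenyl)ethyl]-2-phenyl-1,3-dioxan-4-yl]ethyl}-2,6-dimethoxyphenol 10 (not isolated)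
Conditions: H2 (1 atm), 10% Pd/C, EtOAc–MeOH, rt; then Pd(OH)2/C, AcOH (cat.), H2 (1 atm), rt
Reagents that add atoms: none
Why: Heterogeneous hydrogenation saturates both styryl bonds and cleaves the two aryl benzyl ethers under neutral conditions to give 10; acid is added only afterwards, when no allylic C–O bond is left, to hydrogenolyse the benzylidene acetal; C3 and C5 are not touched.

## Compound list

1 | cis-cyclopent-4-ene-1,3-diol (meso, (1R,3S)) | O[C@H]1C[C@@H](O)C=C1 | starting material
2 | (1R,3s,5S)-3-phenyl-2,4-dioxabicyclo[3.2.1]oct-6-ene (meso, phenyl exo) | O2[C@H]1C[C@@H](O[C@H]2c3ccccc3)C=C1 | intermediate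
3 | 4-(benzyloxy)-3-methoxybenzaldehyde | O=Cc1ccc(OCc2ccccc2)c(OC)c1 | starting material
4 | 1-(benzyloxy)-4-ethenyl-2-methoxybenzene | C=Cc1ccc(OCc2ccccc2)c(OC)c1 | intermediate
5 | (2S,4R,6S)-4-{(E)-2-[4-(benzyloxy)-3-methoxyphenyl]ethenyl}-6-ethenyl-2-phenyl-1,3-dioxane | O2[C@H](C=C)C[C@@H](O[C@H]2c3ccccc3)/C=C/c4ccc(OCc5ccccc5)c(OC)c4 | intermediate
6 | 4-hydroxy-3,5-dimethoxybenzaldehyde (syringaldehyde) | COc1cc(C=O)cc(OC)c1O | starting material
7 | 4-(benzyloxy)-3,5-dimethoxybenzaldehyde | COc1cc(C=O)cc(OC)c1OCc1ccccc1 | intermediate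
8 | 2-(benzyloxy)-5-ethenyl-1,3-dimethoxybenzene | COc1cc(C=C)cc(OC)c1OCc1ccccc1 | intermediate
9 | (2R,4S,6R)-4-{(E)-2-[4-(benzyloxy)-3,5-dimethoxyphenyl]ethenyl}-6-{(E)-2-[4-(benzyloxy)-3-methoxyphenyl]ethenyl}-2-phenyl-1,3-dioxane | O2[C@H](/C=C/c6cc(OC)c(OCc7ccccc7)c(OC)c6)C[C@@H](O[C@H]2c3ccccc3)/C=C/c4ccc(OCc5ccccc5)c(OC)c4 | intermediate
10 | 4-{2-[(2R,4R,6S)-6-[2-(4-hydroxy-3-methoxyphenyl)ethyl]-2-phenyl-1,3-dioxan-4-yl]ethyl}-2,6-dimethoxyphenol | O2[C@H](CCc6cc(OC)c(O)c(OC)c6)C[C@@H](O[C@H]2c3ccccc3)CCc4ccc(O)c(OC)c4 | intermediate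
11 | (3R,5S)-1-(4-hydroxy-3,5-dimethoxyphenyl)-7-(4-hydroxy-3-methoxyphenyl)heptane-3,5-diol | COc1cc(CC[C@H](O)C[C@H](O)CCc2cc(OC)c(O)c(OC)c2)ccc1O | target

## Step count and risk

Total step count: 7. Longest linear sequence: 4 steps (1 → 2 → 5 → 9 → 11; the branch 6 → 7 → 8 → 9 → 11 is equally long).

**Step 3 (key step).**
- What may go wrong: insufficient discrimination between the two enantiotopic olefinic carbons of this untested bicycle. Nothing later in the route can raise the enantiomeric purity. Ring-opening oligomerisation of 2 and a second cross-metathesis of the new vinyl group with 4 are the other failure processes.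
- Within the same approach, a chiral molybdenum imido alkylidene can replace the Ru complex, and the order of 4 and 8 can be exchanged if only the "wrong" ligand antipode is at hand.
- Fallback (known boron-aldol chemistry, from 3 and 7 back to 11): Claisen–Schmidt condensation of 3 with acetone gives (E)-4-[4-(benzyloxy)-3-methoxyphenyl]but-3-en-2-one F1. Wittig reaction of 7 with (triphenylphosphoranylidene)acetaldehyde gives (E)-3-[4-(benzyloxy)-3,5-dimethoxyphenyl]prop-2-enal F2. The diisopinocampheylboron enolate of F1 (Ipc2BCl antipode chosen for the 5S product, Et3N, Et2O, −78 °C) adds to F2 to give (1E,5S,6E)-1-[4-(benzyloxy)-3-methoxyphenyl]-7-[4-(benzyloxy)-3,5-dimethoxyphenyl]-5-hydroxyhepta-1,6-dien-3-one F3. Narasaka–Prasad reduction (Et2BOMe, NaBH4, THF–MeOH, −78 °C) should give (1E,3S,5R,6E)-1-[4-(benzyloxy)-3,5-dimethoxyphenyl]-7-[4-(benzyloxy)-3-methoxyphenyl]hepta-1,6-diene-3,5-diol F4. Diimide reduction of both styryl bonds gives (3R,5S)-1-[4-(benzyloxy)-3,5-dimethoxyphenyl]-7-[4-(benzyloxy)-3-methoxyphenyl]heptane-3,5-diol F5, and hydrogenolysis (H2, Pd/C) returns to 11.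

**Step 1.**
- What may go wrong: acetal exchange stopping at open mixed acetals or oligomers, because bridging needs the diaxial envelope; acid-induced ionisation of the bis-allylic diol.
- Fallback (boron tether formed without acid, from 1 back to 11): 1 and phenylboronic acid (toluene, MgSO4, rt) give meso (1R,5S)-3-phenyl-2,4-dioxa-3-borabicyclo[3.2.1]oct-6-ene F6. Ring-opening/cross-metathesis with 4 under the conditions of step 3 gives (4R,6S)-4-{(E)-2-[4-(benzyloxy)-3-methoxyphenyl]ethenyl}-6-ethenyl-2-phenyl-1,3,2-dioxaborinane F7. Cross-metathesis with 8 as in step 6 gives (4S,6R)-4-{(E)-2-[4-(benzyloxy)-3,5-dimethoxyphenyl]ethenyl}-6-{(E)-2-[4-(benzyloxy)-3-methoxyphenyl]ethenyl}-2-phenyl-1,3,2-dioxaborinane F8. Hydrogenation (H2, Pd/C, EtOAc–MeOH) gives 4-{2-[(4R,6S)-6-[2-(4-hydroxy-3-methoxyphenyl)ethyl]-2-phenyl-1,3,2-dioxaborinan-4-yl]ethyl}-2,6-dimethoxyphenol F9, which is not isolated; transesterification with pinacol in methanol releases 11.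

**Step 6.**
- What may go wrong: secondary metathesis at the internal styryl bond of 5, which would exchange the aryl groups and erode both constitutional and enantiomeric purity; homodimerisation of 8 outrunning the cross reaction; slow turnover at the hindered vinyl group.
- Fallback (C1–aryl bond by cross-coupling instead of C1=C2 by metathesis, from 5 back to 10): benzylation of commercial 4-bromo-2,6-dimethoxyphenol gives 2-(benzyloxy)-5-bromo-1,3-dimethoxybenzene F10. Chemoselective hydroboration of the terminal vinyl group of 5 with 9-BBN (THF, 0 °C to rt) gives 9-{2-[(2S,4R,6R)-6-{(E)-2-[4-(benzyloxy)-3-methoxyphenyl]ethenyl}-2-phenyl-1,3-dioxan-4-yl]ethyl}-9-borabicyclo[3.3.1]nonane F11, used without isolation. B-alkyl Suzuki–Miyaura coupling with F10 (Pd(dppf)Cl2, aq. K3PO4, DMF, 60 °C) gives (2S,4R,6R)-4-{2-[4-(benzyloxy)-3,5-dimethoxyphenyl]ethyl}-6-{(E)-2-[4-(benzyloxy)-3-methoxyphenyl]ethenyl}-2-phenyl-1,3-dioxane F12. The conditions of step 7 take F12 to 10 and on to 11.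

**Step 7.**
- What may go wrong: hydrogenolysis of the allylic C3–O and C5–O bonds before the styryl double bonds are saturated, giving deoxygenated chains; incomplete cleavage of the benzylidene acetal.
- Fallback (alkenes reduced without a metal surface, from 9 back to 11): diimide reduction of 9 (2-nitrobenzenesulfonohydrazide, Et3N, CH2Cl2, rt) gives (2R,4R,6S)-4-{2-[4-(benzyloxy)-3,5-dimethoxyphenyl]ethyl}-6-{2-[4-(benzyloxy)-3-methoxyphenyl]ethyl}-2-phenyl-1,3-dioxane F13, which has no allylic C–O bond left; hydrogenolysis (H2, Pd(OH)2/C, MeOH–EtOAc, cat. AcOH) then gives 11.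

## Further compounds

F1 | step 3 | (E)-4-[4-(benzyloxy)-3-methoxyphenyl]but-3-en-2-one | CC(=O)/C=C/c1ccc(OCc2ccccc2)c(OC)c1
F2 | step 3 | (E)-3-[4-(benzyloxy)-3,5-dimethoxyphenyl]prop-2-enal | O=C/C=C/c1cc(OC)c(OCc2ccccc2)c(OC)c1
F3 | step 3 | (1E,5S,6E)-1-[4-(benzyloxy)-3-methoxyphenyl]-7-[4-(benzyloxy)-3,5-dimethoxyphenyl]-5-hydroxyhepta-1,6-dien-3-one | COc1cc(/C=C/C(=O)C[C@H](O)/C=C/c2cc(OC)c(OCc3ccccc3)c(OC)c2)ccc1OCc1ccccc1
F4 | step 3 | (1E,3S,5R,6E)-1-[4-(benzyloxy)-3,5-dimethoxyphenyl]-7-[4-(benzyloxy)-3-methoxyphenyl]hepta-1,6-diene-3,5-diol | COc1cc(/C=C/[C@H](O)C[C@H](O)/C=C/c2cc(OC)c(OCc3ccccc3)c(OC)c2)ccc1OCc1ccccc1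
F5 | step 3 | (3R,5S)-1-[4-(benzyloxy)-3,5-dimethoxyphenyl]-7-[4-(benzyloxy)-3-methoxyphenyl]heptane-3,5-diol | COc1cc(CC[C@H](O)C[C@H](O)CCc2cc(OC)c(OCc3ccccc3)c(OC)c2)ccc1OCc1ccccc1
F6 | step 1 | (1R,5S)-3-phenyl-2,4-dioxa-3-borabicyclo[3.2.1]oct-6-ene (meso) | O2[C@H]1C[C@@H](OB2c3ccccc3)C=C1
F7 | step 1 | (4R,6S)-4-{(E)-2-[4-(benzyloxy)-3-methoxyphenyl]ethenyl}-6-ethenyl-2-phenyl-1,3,2-dioxaborinane | O2[C@H](C=C)C[C@@H](OB2c3ccccc3)/C=C/c4ccc(OCc5ccccc5)c(OC)c4
F8 | step 1 | (4S,6R)-4-{(E)-2-[4-(benzyloxy)-3,5-dimethoxyphenyl]ethenyl}-6-{(E)-2-[4-(benzyloxy)-3-methoxyphenyl]ethenyl}-2-phenyl-1,3,2-dioxaborinane | O2[C@H](/C=C/c6cc(OC)c(OCc7ccccc7)c(OC)c6)C[C@@H](OB2c3ccccc3)/C=C/c4ccc(OCc5ccccc5)c(OC)c4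
F9 | step 1 | 4-{2-[(4R,6S)-6-[2-(4-hydroxy-3-methoxyphenyl)ethyl]-2-phenyl-1,3,2-dioxaborinan-4-yl]ethyl}-2,6-dimethoxyphenol | O2[C@H](CCc6cc(OC)c(O)c(OC)c6)C[C@@H](OB2c3ccccc3)CCc4ccc(O)c(OC)c4
F10 | step 6 | 2-(benzyloxy)-5-bromo-1,3-dimethoxybenzene | COc1cc(Br)cc(OC)c1OCc1ccccc1
F11 | step 6 | 9-{2-[(2S,4R,6R)-6-{(E)-2-[4-(benzyloxy)-3-methoxyphenyl]ethenyl}-2-phenyl-1,3-dioxan-4-yl]ethyl}-9-borabicyclo[3.3.1]nonane | O2[C@H](CCB6C7CCCC6CCC7)C[C@@H](O[C@H]2c3ccccc3)/C=C/c4ccc(OCc5ccccc5)c(OC)c4
F12 | step 6 | (2S,4R,6R)-4-{2-[4-(benzyloxy)-3,5-dimethoxyphenyl]ethyl}-6-{(E)-2-[4-(benzyloxy)-3-methoxyphenyl]ethenyl}-2-phenyl-1,3-dioxane | O2[C@H](CCc6cc(OC)c(OCc7ccccc7)c(OC)c6)C[C@@H](O[C@H]2c3ccccc3)/C=C/c4ccc(OCc5ccccc5)c(OC)c4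
F13 | step 7 | (2R,4R,6S)-4-{2-[4-(benzyloxy)-3,5-dimethoxyphenyl]ethyl}-6-{2-[4-(benzyloxy)-3-methoxyphenyl]ethyl}-2-phenyl-1,3-dioxane | O2[C@H](CCc6cc(OC)c(OCc7ccccc7)c(OC)c6)C[C@@H](O[C@H]2c3ccccc3)CCc4ccc(OCc5ccccc5)c(OC)c4
A1 | alternative 1 | (5R)-1-[4-(benzyloxy)-3-methoxyphenyl]-7-[4-(benzyloxy)-3,5-dimethoxyphenyl]-5-hydroxyheptan-3-one | COc1cc(CCC(=O)C[C@H](O)CCc2cc(OC)c(OCc3ccccc3)c(OC)c2)ccc1OCc1ccccc1
A2 | alternative 2 | (1E,6E)-1-(4-hydroxy-3,5-dimethoxyphenyl)-7-(4-hydroxy-3-methoxyphenyl)hepta-1,6-diene-3,5-dione | COc1cc(/C=C/C(=O)CC(=O)/C=C/c2cc(OC)c(O)c(OC)c2)ccc1O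
A3 | alternative 2 | 1-(4-hydroxy-3,5-dimethoxyphenyl)-7-(4-hydroxy-3-methoxyphenyl)heptane-3,5-dione | COc1cc(CCC(=O)CC(=O)CCc2cc(OC)c(O)c(OC)c2)ccc1O
A4 | alternative 3 | (2E,5R)-1-[4-(benzyloxy)-3-methoxyphenyl]-7-[4-(benzyloxy)-3,5-dimethoxyphenyl]-5-hydroxyhept-2-en-1-one | COc1cc(C(=O)/C=C/C[C@H](O)CCc2cc(OC)c(OCc3ccccc3)c(OC)c2)ccc1OCc1ccccc1
A5 | alternative 3 | 1-[4-(benzyloxy)-3-methoxyphenyl]-2-[(2R,4R,6R)-6-{2-[4-(benzyloxy)-3,5-dimethoxyphenyl]ethyl}-2-phenyl-1,3-dioxan-4-yl]ethan-1-one | COc1cc(C(=O)C[C@H](O5)C[C@H](O[C@H]5c6ccccc6)CCc2cc(OC)c(OCc3ccccc3)c(OC)c2)ccc1OCc1ccccc1
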